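The ratio of open intermediate to substrate is worth reading against the reagent still free. You count that reagent as the charge, less one per substrate gone and one more per over-reaction product.

| flask | substrate | reagent | capture agent | remark | time |
|---|---|---|---|---|---|
| Sunday's | 0.75 M | 1.5 M | 0.45 M | run made earlier |  |
| Friday's | 3 M | 1.5 M | 0.45 M | run made earlier |  |
| Thursday's | 1.5 M | 1.5 M | 0.23 M | run made earlier |  |
| flask | 1.5 M | 1.50 M | 0.450 M |  | 8.0 h |

| run | time / h | target / % | open intermediate / % | trapped intermediate / % | substrate / % | over-reaction product / % | isomer of the product / % |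
|---|---|---|---|---|---|---|---|
| Sunday's | 0.667 | 1.7 | 18.6 | 0 | 77.5 | 0.3 | 0 |
| Sunday's | 1.00 | 5.4 | 20.0 | 0 | 75.2 | 2.1 | 0.4 |
| Sunday's | 1.33 | 2.8 | 18.3 | 0 | 74.4 | 3.2 | 1.2 |
| Sunday's | 2.50 | 3.6 | 16.3 | 2.0 | 70.1 | 6.3 | 0.4 |
| Sunday's | 3.00 | 1.2 | 14.6 | 0 | 69.6 | 11.1 | 2.4 |
| Sunday's | 5.00 | 2.6 | 13.6 | 2.2 | 61.9 | 15.9 | 3.0 |
| Sunday's | 8.00 | 3.5 | 8.5 | 1.6 | 55.8 | 25.7 | 5.2 |
| Friday's | 1.00 | 2.7 | 12.8 | 1.6 | 82.1 | 0 | 0 |
| Friday's | 2.50 | 2.5 | 10.1 | 0.6 | 79.2 | 3.2 | 3.3 |
| Friday's | 3.00 | 4.0 | 10.2 | 0.5 | 78.1 | 4.8 | 2.1 |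
| Friday's | 5.00 | 1.5 | 6.4 | 1.9 | 75.2 | 8.6 | 1.4 |
| Friday's | 6.00 | 2.2 | 7.6 | 3.4 | 73.8 | 9.5 | 2.1 |
| Friday's | 8.00 | 2.5 | 6.3 | 1.7 | 74.5 | 12.8 | 5.4 |
| Thursday's | 1.50 | 1.8 | 14.9 | 1.2 | 76.2 | 3.7 | 0 |
| Thursday's | 3.00 | 3.7 | 13.7 | 0 | 71.6 | 6.9 | 2.0 |
| Thursday's | 5.00 | 3.8 | 11.8 | 1.7 | 68.5 | 14.0 | 2.3 |
| Thursday's | 6.00 | 2.0 | 8.6 | 1.2 | 67.4 | 16.4 | 2.7 |
| Thursday's | 8.00 | 2.5 | 7.9 | 2.7 | 64.1 | 19.1 | 2.1 |

(standard deviation of a reading: 1 percentage point)



* the species that holds most of what was charged as substrate, at 8.0 h (target / isomer of the product / open intermediate / trapped intermediate / over-reaction product / substrate)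
* the largest share itself, whichever of these holds it, in percent of the substrate charged

Thursday's reading at 8.00 h has the flask's substrate and reagent charges:

free reagent = 0.675 M

open intermediate / (substrate × free reagent) = 0.183 /M

This is the binding quotient, a reading with scatter. Sunday's run at 1.00 h reads 0.205 /M and Friday's at 1.00 h reads 0.162 /M.

Turn the substrate charge first. By hand, less reagent per substrate should leave a larger share unreacted, and it does: at 8.00 h Friday's run holds 74.5% substrate against Sunday's 55.8%. The flask's substrate and reagent charges match Thursday's, so you start from Thursday's 64.1% substrate.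

Then turn the capture agent, which the flask has at twice Thursday's. Suppose trapped intermediate gained Thursday's 2.7% again. Substrate and open intermediate would share that loss in their own ratio, leaving:

substrate = 61.7%

But at 8.00 h Sunday's and Friday's trapped readings, 1.6% and 1.7% at the flask's capture agent and other substrate charges, stand below Thursday's 2.7%, with a scatter of 1 percentage point. So I commit to the middle, 62.9% substrate, ahead of Thursday's 19.1% over-reaction product.

The forecast names substrate at 65%, above my figure, finding that Thursday's run suggests “capture agent barely affects substrate loss”.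

The flask gives substrate at 63.3%.

    target ⇌ isomer of the product (K = 1.60, k = 0.240 /h)
    reagent + target → over-reaction product (k = 0.990 /M/h)
    open intermediate + capture agent → trapped intermediate (k = 0.0660 /M/h)
    open intermediate ⇌ target + by-product (K = 22.0 M, k = 0.270 /h)
    substrate + reagent ⇌ open intermediate (K = 0.190 /M, k = 2.60 /M/h)

The forward step of substrate with reagent has a half-life of 0.18 h at the charged amounts, counted without the way back, which is short against 8.0 h. With 43% of the reagent left in the flask, the quotient gives 7.49% open intermediate, against 7.69% in the flask. The neighbour charged with 0.38 M substrate ends at 51.1% substrate with 81% of its reagent left, so the quotient gives 11.3% open intermediate, and that neighbour holds 11.5%.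

The data were computed with made-up constants; the scatter is artificial.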